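The coupling partner is the reagent in question: theta feeds it over 5.0 min, delta has it from the start, and epsilon feeds the substrate instead.

the same everywhere: second catalyst 48 mM
- violet: substrate 0.30 M; coupling partner 0.30 M; free catalyst 1.5 mM; run made earlier
- grey: substrate 0.15 M; coupling partner 0.30 M; free catalyst 1.5 mM; run made earlier
- blue: substrate 0.22 M; coupling partner 0.30 M; free catalyst 1.5 mM; run made earlier
- teal: substrate 0.30 M; coupling partner 0.30 M; free catalyst 3 mM; run made earlier
- theta: substrate 0.30 M; coupling partner 0.300 M (fed, over 5.0 min); free catalyst 1.5 mM; all else is in the flask from the start; the feed brings no volume worth counting; time 25 min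
- delta: substrate 0.30 M; coupling partner 0.300 M; free catalyst 1.5 mM; everything together at the start; time 25 min
- epsilon: substrate 0.30 M (fed, over 5.0 min); coupling partner 0.300 M; free catalyst 1.5 mM; all else is in the flask from the start; the feed brings no volume worth counting; time 25 min

| run | time / min | product / % | substrate / % |
|---|---|---|---|
| violet | 2.00 | 35.7 | 34.6 |
| violet | 4.00 | 46.3 | 12.8 |
| violet | 8.00 | 48.9 | 1.8 |
| violet | 12.0 | 47.2 | 0 |
| violet | 25.0 | 45.8 | 0 |
| grey | 2.50 | 41.4 | 27.0 |
| grey | 5.00 | 48.7 | 8.0 |
| grey | 8.00 | 48.4 | 1.8 |
| grey | 15.0 | 40.5 | 0.7 |
| grey | 30.0 | 40.3 | 0 |
| blue | 2.50 | 37.4 | 28.0 |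
| blue | 5.00 | 48.1 | 7.8 |
| blue | 8.00 | 47.8 | 1.7 |
| blue | 15.0 | 46.8 | 0 |
| blue | 30.0 | 45.5 | 0 |
| teal | 2.50 | 51.4 | 7.4 |
| teal | 8.00 | 54.2 | 0.8 |
| teal | 15.0 | 50.2 | 0.4 |
| teal | 20.0 | 50.1 | 0.5 |
| teal | 30.0 | 48.0 | 0.8 |

(each reading ± 1 percentage point)

- a reading or a percentage of product counts all its forms, free or not

- the flask that comes out highest in amount of product, in percent of the substrate charged, or "all alike" when all lie within 1.5 percentage points (theta / delta / epsilon / all alike)
- product at the end, in percent of the substrate charged, theta
- product at the end, in percent of the substrate charged, delta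
- product at the end, in percent of the substrate charged, epsilon

Follow one substrate molecule through violet. By 2.00 min the flask has consumed 65.4 % of the substrate and shows 35.7 % product, so a consumed molecule has a chance of 54.6 % at the fork. Grey reads 56.7 % at half the substrate. This steady chance, a selectivity, gives the bench rule: yield is chance times conversion, and a slow feed merely delays. Violet's last reading stands lower than that chance, at 45.8 %, and by the rule that figure serves for theta, delta and epsilon alike.

But the earlier runs held their partner from the start, so the rule is untested where partner comes late. The border is the arrival share: substrate half-life over feed time, the fraction of a fed charge that has entered after one half-life. The pseudo-first-order decay in violet reads a half-life of 1.31 min, so the share is 26.1 %. In theta, then, by this reckoning a quarter of the partner charge, 0.0784 M per starting volume, has entered when 0.150 M of substrate is consumed. The chance read in violet is therefore not carried over to theta. My own reckoning puts theta below delta by more than the margin, and epsilon, with its partner charged from the start, near delta.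

The forecast gives theta 46 %, delta 46 % and epsilon 45.5 %, with the highest all alike, though it adds that “theta carries a risk from early partner starvation”. On theta the reckoning above parts from it.

The flasks give theta 32.5 %, delta 46.7 % and epsilon 43.1 %; the highest is delta.

    open intermediate → decomposed reagent (k = 0.00767 s⁻¹)
    coupling partner + catalyst intermediate → second catalyst + product (k = 16.5 M⁻¹ s⁻¹)
    second catalyst + product → spent catalyst (k = 0.0499 M⁻¹ s⁻¹)
    second catalyst + open intermediate ⇌ catalyst intermediate (K = 0.160 M⁻¹, k = 9.72 M⁻¹ s⁻¹)
    substrate + free catalyst → free catalyst + open intermediate (k = 5.73 M⁻¹ s⁻¹)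
    crystals ⇌ product, rate k6*(cs6 - [product]) while solid is left; crystals form when [product] > cs6 (solubility = 0.0790 M, k = 1.03 s⁻¹)

Two steps at the fork of open intermediate act together in theta's loss, its decomposition as the largest single effect and the back reaction of catalyst intermediate as a part: the gap of 14 percentage points between delta and theta falls to 0.21 points with the decomposition removed, and to 4.8 points with the back reaction removed. The arrival share puts theta's substrate at the end of the feed at 7.02 % of the charge; 7.59 % stood there, beside 43.1 % decomposed reagent. In epsilon the same share gives a standing substrate of 37.7 % of the charge; 35.8 % stood at 5.00 min, with decomposed reagent at 13.3 %, less than theta's.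

The data stem from a simulated flask from invented constants.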